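The synthesis opens the cyclohexane ring (ring A) of the hydrindane at C3a–C7a and C4–C5. In ring A, C7a, C3a and the quaternary C4 are adjacent, and C1–C3 of the cyclopentane (ring B) link C7a to C3a. With a diene terminus on C7a, an enal double bond on C3a=C4 and C1–C3 as tether, one catalytic asymmetric intramolecular Diels–Alder reaction closes both rings and sets C3a, C4 and C7a. Its precursor is the acyclic (2E,7E)-2,7-dimethyldeca-2,7,9-trienal 10 with a 1,3-dithiane at C6. The derived C1 ketone 15 is joined to an alkenyllithium made from D-malic acid, and palladium–formate hydrogenolysis sets C1.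

Key step: step 6

Labels: C1–C7a follow indane numbering. Ca is the alkene carbon bonded to C1 and Cb is the CH that bears CH2OAc. The lactone atoms are O1', C2' (C=O), C3' (CHOH), C4' and C5'. α is the face opposite the angular methyl and β is the face of that methyl.
Assumption: the facial sense of the (S)-oxazaborolidinium catalyst in step 6 is taken from the formyl C–H···O binding model for 2-substituted enals; the (R)-catalyst is equally accessible if the sense is opposite.

Step 1
Reactants: 1 acrolein; 2 2-(triphenylphosphoranylidene)propanal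
Product: 3 (2E)-2-methylpenta-2,4-dienal
Conditions: 1 (2 equiv), CH2Cl2, 0 → 23 °C
Reagents that add atoms: none
Why: Wittig olefination with the formyl-stabilised ylide gives the E-alkene, attacks unhindered acrolein much faster than the α-branched product 3, and avoids a polymerisation-prone crossed aldol of acrolein.

Step 2
Reactants: 3 (2E)-2-methylpenta-2,4-dienal; 4 propane-1,3-dithiol
Product: 5 2-[(2E)-penta-2,4-dien-2-yl]-1,3-dithiane
Conditions: BF3·OEt2 (0.1 equiv), CH2Cl2, −40 → 0 °C
Reagents that add atoms: none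
Why: Lewis-acid-catalysed dithioacetalisation of an enal is fast at low temperature, the α-methyl group slows conjugate thiol addition, and the E-alkene is not touched.

Step 3
Reactants: 5 2-[(2E)-penta-2,4-dien-2-yl]-1,3-dithiane; 6 3-bromo-1,1-dimethoxypropane
Product: 8 2-(3,3-dimethoxypropyl)-2-[(2E)-penta-2,4-dien-2-yl]-1,3-dithiane, via lithiated dithiane 7 (not isolated)
Conditions: n-BuLi, THF, −78 → −30 °C; 6, −78 → 0 °C
Reagents that add atoms: none
Why: In this Corey–Seebach umpolung alkylation the sulfur-stabilised pentadienyl anion 7 carries most of its charge at the dithiane carbon, so in THF without polar additives it takes primary alkyl halides at that α-carbon, and the extended anion keeps the more stable E geometry.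

Step 4
Reactants: 8 2-(3,3-dimethoxypropyl)-2-[(2E)-penta-2,4-dien-2-yl]-1,3-dithiane
Product: 9 3-{2-[(2E)-penta-2,4-dien-2-yl]-1,3-dithian-2-yl}propanal
Conditions: pyridinium p-toluenesulfonate, acetone–H2O, 50 °C
Reagents that add atoms: water, O
Why: Mild acid-catalysed acetal hydrolysis cleaves only the dimethyl acetal, because the dithiane and the diene are inert to a buffered weak acid.

Step 5
Reactants: 9 3-{2-[(2E)-penta-2,4-dien-2-yl]-1,3-dithian-2-yl}propanal; 2 2-(triphenylphosphoranylidene)propanal
Product: 10 (2E)-2-methyl-5-{2-[(2E)-penta-2,4-dien-2-yl]-1,3-dithian-2-yl}pent-2-enal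
Conditions: PhMe, 60 °C
Reagents that add atoms: none
Why: Wittig olefination with the same stabilised ylide gives the (2E)-2-methylenal, and the moderate temperature keeps an uncatalysed racemic cycloaddition of 10 from starting.

Step 6
Reactants: 10 (2E)-2-methyl-5-{2-[(2E)-penta-2,4-dien-2-yl]-1,3-dithian-2-yl}pent-2-enal
Product: 11 (3a'S,4'R,7a'S)-4',7a'-dimethyl-2',3',3a',4',5',7a'-hexahydrospiro[1,3-dithiane-2,1'-indene]-4'-carbaldehyde
Conditions: (S)-tetrahydro-3,3-diphenyl-1-(o-tolyl)-1H,3H-pyrrolo[1,2-c][1,3,2]oxazaborole (20 mol %) + (CF3SO2)2NH (20 mol %), CH2Cl2, −78 → −20 °C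
Reagents that add atoms: none
Why: The boron of the N-protonated oxazaborolidine binds the formyl oxygen of 10, a formyl C–H···O contact holds the s-trans enal over one phenyl ring, and the tethered diene adds in a concerted but asynchronous [4+2] process in which C3a–C7a runs ahead of C4–C5; the imide acid is chosen as activator because an aluminium halide would be thiophilic. The closest known reactions are the chiral-Lewis-acid-catalysed type 1 intramolecular Diels–Alder cyclisations of 2-methyldeca-2,7,9-trienal and related trienals to trans-hydrindene carbaldehydes. The cyclohexene closes through the two new σ-bonds of the cycloaddition, and the cyclopentane closes at the same moment as the fused five-membered ring spanned by the tether C1–C2–C3 between C7a and C3a. C4 is tied to C3a by suprafacial addition to the E-enal (CHO cis to H-3a); C7a is tied to C3a by the endo position of the formyl group, which puts the tether exo and so the angular methyl and H-3a on opposite faces; the absolute sense of all three comes from the catalyst, whose phenyl group covers the C2-Si face so that the diene meets the C2-Re/C3-Si face. The step needs endo, facial and rate selectivity: the E geometry of both alkenes, the three-atom tether and the achiral geminal dithiane (reactive-rotamer effect, no basic oxygen) secure the first two, and the methyl group that points inside the s-cis diene remains the rate risk.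

Step 7
Reactants: 11 spiro dithiane carbaldehyde
Product: 13 (3a'S,7a'S)-4',4',7a'-trimethyl-2',3',3a',4',5',7a'-hexahydrospiro[1,3-dithiane-2,1'-indene], via hydrazone 12 (not isolated)
Conditions: N2H4·H2O, diethylene glycol, 120 °C; KOH, 200 °C
Reagents that add atoms: none
Why: Wolff–Kishner reduction (Huang-Minlon procedure) turns the non-enolisable neopentyl aldehyde into the second C4 methyl group, and the dithiane masks C1 from hydrazine and, like the isolated alkene, is stable to base and heat.

Step 8
Reactants: 13 gem-dimethyl spiro dithiane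
Product: 14 (3aS,7aS)-4,4,7a-trimethyl-2,3,3a,4,5,7a-hexahydro-1H-inden-1-one
Conditions: MeI, CaCO3, MeCN–H2O (9:1), 55 °C
Reagents that add atoms: water, O
Why: In this alkylative dithiane hydrolysis S-methylation makes sulfur a leaving group, strain relief at the crowded spiro carbon helps thionium formation, and CaCO3 keeps the medium neutral so that the alkene and the ring fusion are safe.

Step 9
Reactants: 14 (3aS,7aS)-4,4,7a-trimethyl-2,3,3a,4,5,7a-hexahydro-1H-inden-1-one
Product: 15 (3aS,7aS)-4,4,7a-trimethyloctahydro-1H-inden-1-one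
Conditions: H2 (1 atm), 10% Pd on carbon, EtOAc, 23 °C
Reagents that add atoms: none
Why: Heterogeneous catalytic hydrogenation of the cis-disubstituted C6=C7 alkene is placed after sulfur removal so that the catalyst is not poisoned, creates no stereocentre and leaves the hindered ketone.

Step 10
Reactants: 16 (tert-butyldimethylsilyloxy)acetaldehyde; 17 ethyl (triphenylphosphoranylidene)acetate
Product: 19 ethyl (2Z)-2-bromo-4-(tert-butyldimethylsilyloxy)but-2-enoate, via bromo ylide 18 (not isolated)
Conditions: 17, N-bromosuccinimide, CH2Cl2, −20 °C; 16, 23 °C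
Reagents that add atoms: N-bromosuccinimide, O=C1CCC(=O)N1Br
Why: Bromination of the stabilised ylide followed by Wittig olefination gives the 2-bromoenoate with ester and CH2OSi trans (Z descriptor), which is the geometry the chair transition state of step 14 needs.

Step 11
Reactants: 19 ethyl (2Z)-2-bromo-4-(tert-butyldimethylsilyloxy)but-2-enoate
Product: 20 (2Z)-2-bromo-4-(tert-butyldimethylsilyloxy)but-2-en-1-ol
Conditions: i-Bu2AlH (2.2 equiv), CH2Cl2, −78 °C
Reagents that add atoms: none
Why: 1,2-Reduction of the enoate at low temperature gives the allylic alcohol without touching the vinylic C–Br bond, the silyl ether or the alkene geometry.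

Step 12
Reactants: 21 (R)-malic acid
Product: 23 (3R)-3-hydroxy-4-methoxy-4-oxobutanoic acid, via acyloxy anhydride 22 (not isolated)
Conditions: (CF3CO)2O, 0 → 23 °C; evaporate; MeOH, 23 °C
Reagents that add atoms: methanol, CO
Why: After anhydride formation, regioselective alcoholysis has methanol open 22 at the carbonyl next to the electron-poor acyloxy carbon and strip the trifluoroacetyl group, so only the distal acid stays free and the chiral-pool stereocentre (future C3') is kept.

Step 13
Reactants: 23 (3R)-3-hydroxy-4-methoxy-4-oxobutanoic acid; 20 (2Z)-2-bromo-4-(tert-butyldimethylsilyloxy)but-2-en-1-ol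
Product: 24 4-[(2Z)-2-bromo-4-(tert-butyldimethylsilyloxy)but-2-en-1-yl] 1-methyl (2R)-2-hydroxybutanedioate
Conditions: dicyclohexylcarbodiimide, 4-(dimethylamino)pyridine (cat.), CH2Cl2, 0 °C
Reagents that add atoms: none
Why: Steglich esterification couples the free acid to the primary allylic alcohol, which outcompetes the hindered, hydrogen-bonded secondary hydroxyl of 23.

Step 14
Reactants: 24 mixed malate diester
Product: 26 (2S,3R)-2-[(2S)-3-bromo-1-(tert-butyldimethylsilyloxy)but-3-en-2-yl]-3-hydroxy-4-methoxy-4-oxobutanoic acid, via dilithio dianion 25 (not isolated)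
Conditions: LiN(SiMe3)2 (2.3 equiv), THF, −78 → 23 °C; 1 M HCl
Reagents that add atoms: none
Why: In this dianionic ester-enolate Claisen (Ireland–Claisen-type) rearrangement of a β-hydroxy allyl ester, the lithium chelate between alkoxide and enolate oxygens fixes the enolate geometry (C3' cis to OLi) and, as in the Fráter–Seebach alkylation of malates, directs bond formation to the face anti to CO2Me (sets C4'), while the chair with CH2OSi equatorial sets Cb and unveils the 2-bromoalkene.

Step 15
Reactants: 26 rearranged acid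
Product: 28 (3R,4R)-4-[(2S)-3-bromo-1-(tert-butyldimethylsilyloxy)but-3-en-2-yl]-3-hydroxyoxolan-2-one, via diol ester 27 (not isolated)
Conditions: BH3·THF, THF, 0 °C; MeOH; pyridinium p-toluenesulfonate, CH2Cl2, 23 °C
Reagents that add atoms: none
Why: Chemoselective borane reduction of the carboxylic acid (faster than the ester or the electron-poor bromoalkene) gives 27, whose new primary hydroxyl lactonises onto the methyl ester and leaves OH and side chain cis without touching a stereocentre.

Step 16
Reactants: 28 hydroxy lactone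
Product: 29 (3R,4R)-4-[(2S)-3-bromo-1-(tert-butyldimethylsilyloxy)but-3-en-2-yl]oxolane-2,3-diol (anomers)
Conditions: i-Bu2AlH (2.5 equiv), CH2Cl2, −78 °C
Reagents that add atoms: none
Why: Partial lactone reduction stops at the aluminium lactolate at −78 °C, and the first equivalent of hydride is consumed by the free hydroxyl.

Step 17
Reactants: 29 lactol diol
Product: 30 (3aR,6R,6aR)-6-[(2S)-3-bromo-1-(tert-butyldimethylsilyloxy)but-3-en-2-yl]-2,2-dimethyltetrahydrofuro[2,3-d][1,3]dioxole
Conditions: Me2C(OMe)2, acetone, pyridinium p-toluenesulfonate, 23 °C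
Reagents that add atoms: 2,2-dimethoxypropane, COC(C)(C)OC
Why: Acid-catalysed transacetalisation ties the lactol hydroxyl and the C3' hydroxyl into a cis-fused dioxolane (the anomeric centre adapts), so one organolithium-stable group masks both the future lactone carbonyl and its hydroxyl.

Step 18
Reactants: 30 bromoalkene acetonide; 15 (3aS,7aS)-4,4,7a-trimethyloctahydro-1H-inden-1-one
Product: 33 C1 tertiary allylic methyl carbonate (1R; carbonate β; side chain α), via alkenyllithium 31 (not isolated), via lithium alkoxide 32 (not isolated)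
Conditions: 30, t-BuLi (2.1 equiv), Et2O, −78 °C; 15, −78 → 0 °C; ClCO2Me, −78 → 23 °C
Reagents that add atoms: methyl chloroformate, COC(=O)Cl
Why: After bromine–lithium exchange, the alkenyllithium undergoes 1,2-addition to the cyclopentanone from the α face opposite the angular methyl, as nucleophiles do with 17-oxo steroids, and the β-alkoxide is acylated in situ to the allylic carbonate (C1 is provisional here).

Step 19
Reactants: 33 tertiary allylic carbonate
Product: 34 hydrogenolysis product with H-1 α and the 1,1-disubstituted alkene (1R,3aS,7aS)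
Conditions: Pd(OAc)2 (10 mol %), n-Bu3P (10 mol %), HCO2H, Et3N, THF, 23 → 45 °C
Reagents that add atoms: none
Why: In this palladium-catalysed formate hydrogenolysis of an allylic carbonate (Tsuji type), zerovalent palladium ionises anti to the β-carbonate and also prefers the α face away from the angular methyl, and the palladium formate passes hydride to the more substituted allyl terminus C1 on that face, which gives the terminal methylene with the side chain β.

Step 20
Reactants: 34 silyl ether
Product: 35 primary alcohol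
Conditions: Bu4NF, THF, 0 → 23 °C
Reagents that add atoms: none
Why: Fluoride-mediated desilylation frees the primary alcohol and leaves the acetonide and the alkene alone.

Step 21
Reactants: 35 primary alcohol
Product: 36 primary acetate
Conditions: Ac2O, pyridine, 4-(dimethylamino)pyridine (cat.), CH2Cl2, 23 °C
Reagents that add atoms: acetic anhydride, CC(=O)OC(C)=O
Why: Nucleophile-catalysed acetylation of the only free hydroxyl installs the acetate before the lactol is unmasked, so this oxygen cannot later add to C2'.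

Step 22
Reactants: 36 acetate acetonide
Product: 37 lactol diol acetate (anomers)
Conditions: AcOH–H2O (4:1), 65 °C
Reagents that add atoms: none
Why: Acid-catalysed ketal hydrolysis in aqueous acetic acid releases the lactol and the C3' hydroxyl, and the acid is too weak to protonate the 1,1-disubstituted alkene or to cleave the acetate.

Step 23
Reactants: 37 lactol diol acetate
Product: 39 target CNP0252518.3, via hydroxy acid 38 (not isolated)
Conditions: NaClO2, NaH2PO4, 2-methylbut-2-ene, t-BuOH–H2O, 23 °C; then pH 3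
Reagents that add atoms: sodium chlorite, [Na+].[O-]Cl=O
Why: Pinnick (chlorite) oxidation acts only on the open hydroxy-aldehyde form of the lactol, as in the chlorite oxidation of aldoses to aldonic acids, so the C3' hydroxyl, the acetate and (with the hypochlorite scavenger) the alkene survive, and 38 closes to the γ-lactone.

Compound list
1 | acrolein | C=CC=O | starting material
2 | 2-(triphenylphosphoranylidene)propanal | CC(C=O)=P(c1ccccc1)(c1ccccc1)c1ccccc1 | starting material
3 | (2E)-2-methylpenta-2,4-dienal | C=C/C=C(C)/C=O | intermediate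
4 | propane-1,3-dithiol | SCCCS | starting material
5 | 2-[(2E)-penta-2,4-dien-2-yl]-1,3-dithiane | C=C/C=C(C)/C1SCCCS1 | intermediate
6 | 3-bromo-1,1-dimethoxypropane | COC(CCBr)OC | starting material
7 | 2-lithio-2-[(2E)-penta-2,4-dien-2-yl]-1,3-dithiane | [Li]C1(SCCCS1)/C(C)=C/C=C | intermediate
8 | 2-(3,3-dimethoxypropyl)-2-[(2E)-penta-2,4-dien-2-yl]-1,3-dithiane | C=C/C=C(C)/C1(CCC(OC)OC)SCCCS1 | intermediate
9 | 3-{2-[(2E)-penta-2,4-dien-2-yl]-1,3-dithian-2-yl}propanal | C=C/C=C(C)/C1(CCC=O)SCCCS1 | intermediate
10 | (2E)-2-methyl-5-{2-[(2E)-penta-2,4-dien-2-yl]-1,3-dithian-2-yl}pent-2-enal, i.e. (2E,7E)-2,7-dimethyldeca-2,7,9-trienal with a 1,3-dithiane at C6 | C=C/C=C(C)/C1(SCCCS1)CC/C=C(C)/C=O | intermediate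
11 | (3a'S,4'R,7a'S)-4',7a'-dimethyl-2',3',3a',4',5',7a'-hexahydrospiro[1,3-dithiane-2,1'-indene]-4'-carbaldehyde (trans-fused, CHO cis to H-3a') | S1CCCSC12CC[C@H]3[C@](C)(C=O)CC=C[C@]23C | intermediate
12 | hydrazone of 11 | S1CCCSC12CC[C@H]3[C@](C)(C=NN)CC=C[C@]23C | intermediate
13 | (3a'S,7a'S)-4',4',7a'-trimethyl-2',3',3a',4',5',7a'-hexahydrospiro[1,3-dithiane-2,1'-indene] | S1CCCSC12CC[C@H]3C(C)(C)CC=C[C@]23C | intermediate
14 | (3aS,7aS)-4,4,7a-trimethyl-2,3,3a,4,5,7a-hexahydro-1H-inden-1-one | O=C1CC[C@H]2C(C)(C)CC=C[C@]12C | intermediate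
15 | (3aS,7aS)-4,4,7a-trimethyloctahydro-1H-inden-1-one | O=C1CC[C@H]2C(C)(C)CCC[C@]12C | intermediate
16 | (tert-butyldimethylsilyloxy)acetaldehyde | O=CCO[Si](C)(C)C(C)(C)C | starting material
17 | ethyl (triphenylphosphoranylidene)acetate | CCOC(=O)C=P(c1ccccc1)(c1ccccc1)c1ccccc1 | starting material
18 | ethyl bromo(triphenylphosphoranylidene)acetate | CCOC(=O)C(Br)=P(c1ccccc1)(c1ccccc1)c1ccccc1 | intermediate
19 | ethyl (2Z)-2-bromo-4-(tert-butyldimethylsilyloxy)but-2-enoate | CCOC(=O)/C(Br)=C/CO[Si](C)(C)C(C)(C)C | intermediate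
20 | (2Z)-2-bromo-4-(tert-butyldimethylsilyloxy)but-2-en-1-ol | OC/C(Br)=C/CO[Si](C)(C)C(C)(C)C | intermediate
21 | (R)-malic acid (D-malic acid) | OC(=O)C[C@@H](O)C(=O)O | starting material
22 | (3R)-2,5-dioxooxolan-3-yl trifluoroacetate | O=C1C[C@@H](OC(=O)C(F)(F)F)C(=O)O1 | intermediate
23 | (3R)-3-hydroxy-4-methoxy-4-oxobutanoic acid | OC(=O)C[C@@H](O)C(=O)OC | intermediate
24 | 4-[(2Z)-2-bromo-4-(tert-butyldimethylsilyloxy)but-2-en-1-yl] 1-methyl (2R)-2-hydroxybutanedioate | O=C(C[C@@H](O)C(=O)OC)OC/C(Br)=C/CO[Si](C)(C)C(C)(C)C | intermediate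
25 | dilithium alkoxide-enolate of 24 (C3' cis to OLi) | [Li]O/C(OC/C(Br)=C/CO[Si](C)(C)C(C)(C)C)=C\[C@@H](O[Li])C(=O)OC | intermediate
26 | (2S,3R)-2-[(2S)-3-bromo-1-(tert-butyldimethylsilyloxy)but-3-en-2-yl]-3-hydroxy-4-methoxy-4-oxobutanoic acid | C=C(Br)[C@H](CO[Si](C)(C)C(C)(C)C)[C@H](C(=O)O)[C@@H](O)C(=O)OC | intermediate
27 | methyl (2R,3R,4S)-5-bromo-4-[(tert-butyldimethylsilyloxy)methyl]-2-hydroxy-3-(hydroxymethyl)hex-5-enoate | C=C(Br)[C@H](CO[Si](C)(C)C(C)(C)C)[C@H](CO)[C@@H](O)C(=O)OC | intermediate
28 | (3R,4R)-4-[(2S)-3-bromo-1-(tert-butyldimethylsilyloxy)but-3-en-2-yl]-3-hydroxyoxolan-2-one (OH and side chain cis) | C=C(Br)[C@H](CO[Si](C)(C)C(C)(C)C)[C@@H]1COC(=O)[C@@H]1O | intermediate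
29 | (3R,4R)-4-[(2S)-3-bromo-1-(tert-butyldimethylsilyloxy)but-3-en-2-yl]oxolane-2,3-diol (anomers) | C=C(Br)[C@H](CO[Si](C)(C)C(C)(C)C)[C@@H]1COC(O)[C@@H]1O | intermediate
30 | (3aR,6R,6aR)-6-[(2S)-3-bromo-1-(tert-butyldimethylsilyloxy)but-3-en-2-yl]-2,2-dimethyltetrahydrofuro[2,3-d][1,3]dioxole | C=C(Br)[C@H](CO[Si](C)(C)C(C)(C)C)[C@@H]1CO[C@@H]2OC(C)(C)O[C@H]12 | intermediate
31 | alkenyllithium from 30 (Li in place of Br) | C=C([Li])[C@H](CO[Si](C)(C)C(C)(C)C)[C@@H]1CO[C@@H]2OC(C)(C)O[C@H]12 | intermediate
32 | lithium (1R,3aS,7aS)-1-alkenyl-4,4,7a-trimethyloctahydro-1H-inden-1-olate (O β, side chain α) | C=C([C@]1(O[Li])CC[C@H]2C(C)(C)CCC[C@]12C)[C@H](CO[Si](C)(C)C(C)(C)C)[C@@H]1CO[C@@H]2OC(C)(C)O[C@H]12 | intermediate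
33 | methyl carbonate of the tertiary allylic alcohol derived from 32 (1R; carbonate β) | C=C([C@]1(OC(=O)OC)CC[C@H]2C(C)(C)CCC[C@]12C)[C@H](CO[Si](C)(C)C(C)(C)C)[C@@H]1CO[C@@H]2OC(C)(C)O[C@H]12 | intermediate
34 | (3aR,6R,6aR)-6-{(2R)-1-(tert-butyldimethylsilyloxy)-3-[(1R,3aS,7aS)-4,4,7a-trimethyloctahydro-1H-inden-1-yl]but-3-en-2-yl}-2,2-dimethyltetrahydrofuro[2,3-d][1,3]dioxole | C=C([C@H]1CC[C@H]2C(C)(C)CCC[C@]12C)[C@H](CO[Si](C)(C)C(C)(C)C)[C@@H]1CO[C@@H]2OC(C)(C)O[C@H]12 | intermediate
35 | primary alcohol from 34 | C=C([C@H]1CC[C@H]2C(C)(C)CCC[C@]12C)[C@H](CO)[C@@H]1CO[C@@H]2OC(C)(C)O[C@H]12 | intermediate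
36 | acetate of 35 | C=C([C@H]1CC[C@H]2C(C)(C)CCC[C@]12C)[C@H](COC(C)=O)[C@@H]1CO[C@@H]2OC(C)(C)O[C@H]12 | intermediate
37 | lactol diol acetate (2',3'-dihydroxyoxolane, anomers) | C=C([C@H]1CC[C@H]2C(C)(C)CCC[C@]12C)[C@H](COC(C)=O)[C@@H]1COC(O)[C@@H]1O | intermediate
38 | open 2,4-dihydroxy acid from 37 | C=C([C@H]1CC[C@H]2C(C)(C)CCC[C@]12C)[C@H](COC(C)=O)[C@H](CO)[C@@H](O)C(=O)O | intermediate
39 | (2R)-2-[(3R,4R)-4-hydroxy-5-oxooxolan-3-yl]-3-[(1R,3aS,7aS)-4,4,7a-trimethyloctahydro-1H-inden-1-yl]but-3-en-1-yl acetate | C=C([C@H]1CC[C@H]2C(C)(C)CCC[C@]12C)[C@H](COC(C)=O)[C@@H]1COC(=O)[C@@H]1O | target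

Total step count: 23. Longest linear sequence: 15 (steps 1–9 and 18–23). The side-chain branch runs over steps 10–17, with step 12 as a one-step side arm.

Steps most likely to fail

Step 6. The cycloaddition may stall. The s-cis rotamer with the methyl group inside is scarce, and two quaternary carbons form next to the spiro carbon. Warming to force turnover would erode facial selectivity, and the sulfur atoms may tie up the acid. The fallback changes the mode of activation and takes the C2 methyl group out of the cycloaddition. It sets out from 9.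
- Wittig olefination with Ph3P=CHCHO gives (2E)-5-{2-[(2E)-penta-2,4-dien-2-yl]-1,3-dithian-2-yl}pent-2-enal F1.
- Iminium catalysis with (2R,5R)-5-benzyl-2-tert-butyl-3-methylimidazolidin-4-one trifluoroacetate in MeCN–H2O is an established route from deca-2,7,9-trienals to trans-hydrindene carbaldehydes and is indifferent to sulfur. It should give the endo adduct (3a'S,4'R,7a'S)-7a'-methyl-2',3',3a',4',5',7a'-hexahydrospiro[1,3-dithiane-2,1'-indene]-4'-carbaldehyde F2, with only one quaternary carbon made in the ring-forming step.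
- KOt-Bu and MeI methylate the aldehyde enolate from the α face, away from the angular methyl, to give the C4' epimer of 11, (3a'S,4'S,7a'S)-4',7a'-dimethyl-2',3',3a',4',5',7a'-hexahydrospiro[1,3-dithiane-2,1'-indene]-4'-carbaldehyde F3.
- C4 ends as CMe2, so its configuration does not matter. Wolff–Kishner reduction through the hydrazone of the epimeric aldehyde F4 comes back to the route at 13.

Step 18. The basic, branched alkenyllithium may enolise the hindered cyclopentanone instead of adding, or the crowded tertiary alkoxide may be acylated incompletely. The fallback replaces carbonyl addition and hydrogenolysis by a stereospecific boronate 1,2-migration. It sets out from 15.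
- KN(SiMe3)2 and PhNTf2 give (3aS,7aS)-4,4,7a-trimethyl-3a,4,5,6,7,7a-hexahydro-3H-inden-1-yl trifluoromethanesulfonate F5.
- Miyaura borylation (bis(pinacolato)diboron, PdCl2(dppf), KOAc, dioxane) gives the alkenyl pinacol boronate F6.
- Hydrogenation with [Ir(cod)(PCy3)(py)]PF6 or Pd on carbon adds hydrogen from the α face and gives the 1β-pinacol boronate of the saturated hydrindane F7.
- Alkenyllithium 31 adds to boron to give the lithium boronate complex F8. Zweifel olefination (I2, then NaOMe) moves C1 onto Ca with retention and comes back to the route at 34, bypassing 33.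

Step 14. On warming, the dianion may fragment to ketene and allyl alkoxide, the bromoalkene may lose HBr to excess amide base, or the chelate may give too little facial bias. The fallback gives up the charged chelate for a neutral silyl ketene acetal on a protected substrate. It sets out from 24.
- Et3SiCl and imidazole give the O-triethylsilyl ether of the mixed malate F9.
- KN(SiMe3)2 and Me3SiCl in THF–DMPU at −78 °C give the trimethylsilyl ketene acetal with C3' cis to OSi F10.
- This undergoes the classical Ireland–Claisen rearrangement through the same chair at 23 °C to give the O-triethylsilyl acid F11. Facial control now comes from the Felkin-type bias of the C3' stereocentre.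
- Borane reduction and ring closure give the O-triethylsilyl lactone F12. At this stage the two chair products are diastereomers (cis and trans lactones) and can be separated.
- Pyridinium p-toluenesulfonate in MeOH removes the secondary triethylsilyl group selectively and comes back to the route at 28.

Further compounds
F1 | step 6 | (2E)-5-{2-[(2E)-penta-2,4-dien-2-yl]-1,3-dithian-2-yl}pent-2-enal | C=C/C=C(C)/C1(SCCCS1)CC/C=C/C=O
F2 | step 6 | (3a'S,4'R,7a'S)-7a'-methyl-2',3',3a',4',5',7a'-hexahydrospiro[1,3-dithiane-2,1'-indene]-4'-carbaldehyde | S1CCCSC12CC[C@H]3[C@H](C=O)CC=C[C@]23C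
F3 | step 6 | (3a'S,4'S,7a'S)-4',7a'-dimethyl-2',3',3a',4',5',7a'-hexahydrospiro[1,3-dithiane-2,1'-indene]-4'-carbaldehyde | S1CCCSC12CC[C@H]3[C@@](C)(C=O)CC=C[C@]23C
F4 | step 6 | hydrazone of the epimeric aldehyde | S1CCCSC12CC[C@H]3[C@@](C)(C=NN)CC=C[C@]23C
F5 | step 18 | (3aS,7aS)-4,4,7a-trimethyl-3a,4,5,6,7,7a-hexahydro-3H-inden-1-yl trifluoromethanesulfonate | O=S(=O)(OC1=CC[C@H]2C(C)(C)CCC[C@]12C)C(F)(F)F
F6 | step 18 | 2-[(3aS,7aS)-4,4,7a-trimethyl-3a,4,5,6,7,7a-hexahydro-3H-inden-1-yl]-4,4,5,5-tetramethyl-1,3,2-dioxaborolane | CC1(C)OB(OC1(C)C)C1=CC[C@H]2C(C)(C)CCC[C@]12C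
F7 | step 18 | 2-[4,4,7a-trimethyloctahydro-1H-inden-1-yl]-4,4,5,5-tetramethyl-1,3,2-dioxaborolane, boron β (cis to the angular methyl), trans-fused | CC1(C)OB(OC1(C)C)[C@H]1CC[C@H]2C(C)(C)CCC[C@]12C
F8 | step 18 | lithium boronate complex of the 1β-boronate and alkenyllithium 31 | [Li+].C=C([B-]1(OC(C)(C)C(C)(C)O1)[C@H]1CC[C@H]2C(C)(C)CCC[C@]12C)[C@H](CO[Si](C)(C)C(C)(C)C)[C@@H]1CO[C@@H]2OC(C)(C)O[C@H]12
F9 | step 14 | O-triethylsilyl ether of the mixed malate | O=C(C[C@@H](O[Si](CC)(CC)CC)C(=O)OC)OC/C(Br)=C/CO[Si](C)(C)C(C)(C)C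
F10 | step 14 | trimethylsilyl ketene acetal with C3' cis to OSi | C[Si](C)(C)O/C(OC/C(Br)=C/CO[Si](C)(C)C(C)(C)C)=C\[C@@H](O[Si](CC)(CC)CC)C(=O)OC
F11 | step 14 | O-triethylsilyl acid | C=C(Br)[C@H](CO[Si](C)(C)C(C)(C)C)[C@H](C(=O)O)[C@@H](O[Si](CC)(CC)CC)C(=O)OC
F12 | step 14 | O-triethylsilyl lactone | C=C(Br)[C@H](CO[Si](C)(C)C(C)(C)C)[C@@H]1COC(=O)[C@@H]1O[Si](CC)(CC)CC
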